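**Plan**
- Retrosynthesis: the depside C(=O)–O bond between ring A and ring B is cut first; ring A is then opened at C2–C3, C4–C5 and C1–C2 to a 4-(benzyloxycarbonyl)-3-pentylcyclobutenone and methoxyacetylene; the cyclobutenone is cut at two ring C–C bonds to a malonamate-derived keteniminium ion and hept-1-yne.
- Enabling feature: in ring A the C2–OH and C4–OMe are meta with C3–H between them, and C1 carries the carboxyl next to C2. This is the pattern left when an alkoxyacetylene (C3, C4) is inserted between a ketene carbonyl carbon (C2) and its α-carbon (C5) and the dienylketene closes onto the ester-bearing terminus (C1).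
- Forward order: four-membered ring, then ring A by the pericyclic benzannulation; ring B is taken ready-made from olivetolic acid and only re-protected; the depside ester is formed last, followed by one hydrogenolysis.
- Stereochemistry: the target has no stereocentre; the single (racemic) centre of the cyclobutenone is erased on aromatisation.

Key step: step 4

Remark: olivetolic acid 16 is treated as a purchasable compound, and methoxyacetylene 9 (boiling near room temperature) is kept and dosed as a cold toluene solution.

**Step 1**
Reactants: 1 mono-benzyl malonate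
Product: 2 benzyl N,N-dimethylmalonamate (benzyl 3-(dimethylamino)-3-oxopropanoate)
Conditions: DCC, HOBt (cat.), Me2NH (2 M in THF), CH2Cl2, 0 °C to rt
Reagents that add atoms: dimethylamine, CNC
Why: Carbodiimide amide coupling of a malonic half-ester with a secondary amine is routine and leaves the benzyl ester untouched.

**Step 2**
Reactants: 2 benzyl N,N-dimethylmalonamate; 3 hept-1-yne
Product: 6 benzyl 4-oxo-2-pentylcyclobut-2-ene-1-carboxylate (racemic), via keteniminium triflate 4 (not isolated), via cyclobuteniminium triflate 5 (not isolated)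
Conditions: Tf2O, 2,4,6-collidine, 3 (3 equiv), ClCH2CH2Cl, −20 °C to 80 °C; then H2O, CH2Cl2, rt
Reagents that add atoms: water, O
Why: Proposed new method: O-triflylation of amide 2 and loss of the acidic C2 proton to collidine should give an α-triflyloxy enamine in equilibrium with keteniminium ion 4, whose central carbon is attacked by the terminal carbon of hept-1-yne while the enamine carbon captures the developing vinyl cation at the pentyl-bearing carbon, so that the ring closes as cyclobuteniminium salt 5 with pentyl next to the ester-bearing carbon and water then hydrolyses the iminium to the ketone; the closest known reaction type is the keteniminium–alkyne [2+2] cycloaddition (Ghosez cyclobutenone synthesis) of alkyl- and aryl-substituted keteniminium triflates, the alkoxycarbonyl substituent being the untested element.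

**Step 3**
Reactants: 7 chloroacetaldehyde dimethyl acetal
Product: 9 methoxyacetylene, via sodium methoxyethynide 8 (not isolated)
Conditions: NaNH2 (3 equiv), liquid NH3, −33 °C; then H2O, −70 °C, distillation into cold toluene
Reagents that add atoms: none
Why: Twofold base-induced β-elimination (loss of methanol, then of HCl) is the classical alkoxyacetylene synthesis from a chloroacetal, the third equivalent of NaNH2 holding the product as its acetylide until the aqueous quench.

**Step 4**
Reactants: 6 benzyl 4-oxo-2-pentylcyclobut-2-ene-1-carboxylate (racemic); 9 methoxyacetylene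
Product: 14 benzyl 2-hydroxy-4-methoxy-6-pentylbenzoate, via vinylketene 10 (not isolated), via vinylcyclobutenone 11 (not isolated), via dienylketene 12 (not isolated), via cyclohexadienone 13 (not isolated)
Conditions: 9 (3 equiv), toluene, sealed tube, 80 °C, then 110 °C
Reagents that add atoms: none
Why: Heating should open 6 by 4π electrocyclic cleavage of the bond between the carbonyl carbon and the ester-bearing carbon to the ester-conjugated vinylketene 10, whose electrophilic carbonyl carbon is attacked by the nucleophilic CH terminus of methoxyacetylene in a ketene–alkyne [2+2] cycloaddition that forms the future C2–C3 and C4–C5 bonds of ring A and gives vinylcyclobutenone 11. A second 4π opening delivers dienylketene 12, and a thermally allowed disrotatory 6π electrocyclisation joins the ketene carbon to the ester-bearing terminus (C1–C2), closing six-membered ring A as cyclohexadienone 13, which tautomerises through its doubly activated C1–H to the hydrogen-bonded salicylate 14. The closest known reaction type is the Danheiser benzannulation of cyclobutenones with alkoxyacetylenes, applied here to a 4-alkoxycarbonyl cyclobutenone. No stereocentre is created: the racemic centre of 6 and the transient sp3 C1 of 13 are erased on aromatisation, and either alkene geometry of 10 converges on 13. The step needs regiocontrol in the [2+2] event only, which the polarisation of the ynol ether (β-carbon nucleophilic) against the ketene (carbonyl carbon electrophilic) secures, placing H at C3 and OMe at C4, so that the methyl ether arrives with the alkyne and the two oxygens of ring A never have to be told apart. Methoxyacetylene has no β-hydrogen for retro-ene loss and the product phenol is chelated to its ester, which should limit alkyne decomposition and trapping of ketenes by the product.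

**Step 5**
Reactants: 14 benzyl 2-hydroxy-4-methoxy-6-pentylbenzoate
Product: 15 2-hydroxy-4-methoxy-6-pentylbenzoic acid
Conditions: H2 (1 atm), 10% Pd/C, EtOAc, rt
Reagents that add atoms: none
Why: Hydrogenolysis of the benzyl ester is neutral and runs at room temperature, so the decarboxylation-prone 6-alkylsalicylic acid should be freed without heat or base.

**Step 6**
Reactants: 16 olivetolic acid (2,4-dihydroxy-6-pentylbenzoic acid)
Product: 17 benzyl 2,4-dihydroxy-6-pentylbenzoate
Conditions: BnBr, KHCO3, DMF, rt
Reagents that add atoms: benzyl bromide, BrCc1ccccc1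
Why: SN2 O-alkylation of the carboxylate is selective because KHCO3 deprotonates the acid but not the phenols.

**Step 7**
Reactants: 17 benzyl 2,4-dihydroxy-6-pentylbenzoate
Product: 18 benzyl 2-hydroxy-6-pentyl-4-(prop-2-en-1-yloxy)benzoate
Conditions: allyl bromide (1.05 equiv), K2CO3, acetone, rt
Reagents that add atoms: allyl bromide, C=CCBr
Why: Williamson etherification should take place at the 4-OH only, since the 2-OH is hydrogen-bonded to the ester carbonyl and is less acidic and less nucleophilic.

**Step 8**
Reactants: 18 benzyl 2-hydroxy-6-pentyl-4-(prop-2-en-1-yloxy)benzoate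
Product: 19 benzyl 2-methoxy-6-pentyl-4-(prop-2-en-1-yloxy)benzoate
Conditions: MeI (excess), K2CO3, DMF, 50 °C
Reagents that add atoms: iodomethane, CI
Why: Williamson methylation under more forcing conditions alkylates the remaining chelated phenol, while the hindered benzyl ester and the allyl ether are inert.

**Step 9**
Reactants: 19 benzyl 2-methoxy-6-pentyl-4-(prop-2-en-1-yloxy)benzoate
Product: 20 benzyl 4-hydroxy-2-methoxy-6-pentylbenzoate
Conditions: Pd(PPh3)4 (cat.), morpholine, THF, rt
Reagents that add atoms: none
Why: Tsuji–Trost deallylation with zerovalent palladium and morpholine as allyl acceptor frees the phenol under conditions that leave benzyl esters and methyl ethers alone.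

**Step 10**
Reactants: 15 2-hydroxy-4-methoxy-6-pentylbenzoic acid; 20 benzyl 4-hydroxy-2-methoxy-6-pentylbenzoate
Product: 22 benzyl 4-[(2-hydroxy-4-methoxy-6-pentylbenzoyl)oxy]-2-methoxy-6-pentylbenzoate, via mixed anhydride 21 (not isolated)
Conditions: (CF3CO)2O, toluene, rt
Reagents that add atoms: none
Why: Mixed-anhydride esterification with trifluoroacetic anhydride is the established depside coupling, in which the chelated, flanked 2-OH of 15 stays passive and the only free phenol of 20 is acylated.

**Step 11**
Reactants: 22 benzyl 4-[(2-hydroxy-4-methoxy-6-pentylbenzoyl)oxy]-2-methoxy-6-pentylbenzoate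
Product: 23 2'-O-methylperlatolic acid
Conditions: H2 (1 atm), 10% Pd/C, EtOAc, rt
Reagents that add atoms: none
Why: Hydrogenolysis cleaves only the benzyl ester, the aryl ester linkage of the depside and the methyl ethers being stable to H2 over Pd/C.

**Compound list**
1 | mono-benzyl malonate (3-(benzyloxy)-3-oxopropanoic acid) | O=C(O)CC(=O)OCc1ccccc1 | starting material
2 | benzyl N,N-dimethylmalonamate (benzyl 3-(dimethylamino)-3-oxopropanoate) | CN(C)C(=O)CC(=O)OCc1ccccc1 | intermediate
3 | hept-1-yne | C#CCCCCC | starting material
4 | N-[2-(benzyloxycarbonyl)ethenylidene]-N-methylmethanaminium trifluoromethanesulfonate (keteniminium triflate) | C[N+](C)=C=CC(=O)OCc1ccccc1.[O-]S(=O)(=O)C(F)(F)F | intermediate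
5 | N-[4-(benzyloxycarbonyl)-3-pentylcyclobut-2-en-1-ylidene]-N-methylmethanaminium trifluoromethanesulfonate (cyclobuteniminium triflate, racemic) | CCCCCC1=CC(=[N+](C)C)C1C(=O)OCc1ccccc1.[O-]S(=O)(=O)C(F)(F)F | intermediate
6 | benzyl 4-oxo-2-pentylcyclobut-2-ene-1-carboxylate (racemic) | CCCCCC1=CC(=O)C1C(=O)OCc1ccccc1 | intermediate
7 | chloroacetaldehyde dimethyl acetal (2-chloro-1,1-dimethoxyethane) | COC(CCl)OC | starting material
8 | sodium methoxyethynide (NaC≡COMe) | [Na+].[C-]#COC | intermediate
9 | methoxyacetylene (methoxyethyne) | C#COC | intermediate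
10 | benzyl (2E)-5-oxo-3-pentylpenta-2,4-dienoate (vinylketene) | O=C=C/C(CCCCC)=C/C(=O)OCc1ccccc1 | intermediate
11 | benzyl (2E)-3-(2-methoxy-4-oxocyclobut-2-en-1-yl)oct-2-enoate (vinylcyclobutenone, racemic) | COC1=CC(=O)C1/C(CCCCC)=C/C(=O)OCc1ccccc1 | intermediate
12 | benzyl (2E,4E)-5-methoxy-7-oxo-3-pentylhepta-2,4,6-trienoate (dienylketene) | O=C=C/C(OC)=C\C(CCCCC)=C\C(=O)OCc1ccccc1 | intermediate
13 | benzyl 4-methoxy-2-oxo-6-pentylcyclohexa-3,5-diene-1-carboxylate (cyclohexadienone, racemic) | COC1=CC(=O)C(C(=O)OCc2ccccc2)C(CCCCC)=C1 | intermediate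
14 | benzyl 2-hydroxy-4-methoxy-6-pentylbenzoate | CCCCCc1cc(OC)cc(O)c1C(=O)OCc1ccccc1 | intermediate
15 | 2-hydroxy-4-methoxy-6-pentylbenzoic acid | CCCCCc1cc(OC)cc(O)c1C(=O)O | intermediate
16 | olivetolic acid (2,4-dihydroxy-6-pentylbenzoic acid) | CCCCCc1cc(O)cc(O)c1C(=O)O | starting material
17 | benzyl 2,4-dihydroxy-6-pentylbenzoate | CCCCCc1cc(O)cc(O)c1C(=O)OCc1ccccc1 | intermediate
18 | benzyl 2-hydroxy-6-pentyl-4-(prop-2-en-1-yloxy)benzoate | C=CCOc1cc(O)c(C(=O)OCc2ccccc2)c(CCCCC)c1 | intermediate
19 | benzyl 2-methoxy-6-pentyl-4-(prop-2-en-1-yloxy)benzoate | C=CCOc1cc(OC)c(C(=O)OCc2ccccc2)c(CCCCC)c1 | intermediate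
20 | benzyl 4-hydroxy-2-methoxy-6-pentylbenzoate | CCCCCc1cc(O)cc(OC)c1C(=O)OCc1ccccc1 | intermediate
21 | 2-hydroxy-4-methoxy-6-pentylbenzoic trifluoroacetic anhydride (mixed anhydride) | CCCCCc1cc(OC)cc(O)c1C(=O)OC(=O)C(F)(F)F | intermediate
22 | benzyl 4-[(2-hydroxy-4-methoxy-6-pentylbenzoyl)oxy]-2-methoxy-6-pentylbenzoate | CCCCCc1cc(OC)cc(O)c1C(=O)Oc1cc(CCCCC)c(C(=O)OCc2ccccc2)c(OC)c1 | intermediate
23 | 2'-O-methylperlatolic acid | CCCCCc1cc(OC)cc(O)c1C(=O)Oc1cc(CCCCC)c(C(=O)O)c(OC)c1 | target

**Step count**
Total: 11 steps. Longest linear sequence: 6 steps (steps 1, 2, 4, 5, 10, 11; the ring B arm, steps 6 to 11, is equally long).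

**Steps most likely to fail**

1. Step 2 (Proposed new method). The push–pull α-triflyloxy enamine may fail to ionise to the keteniminium ion. Alternatively the ester oxygen may capture the developing vinyl cation, closing a six-membered pyrylium ring instead of the four-membered carbocycle. The fallback uses known chemistry at a lower oxidation level; it sets out from hept-1-yne 3 and returns at acid 15.
   - Dichloroketene (Cl3CCOCl, Zn–Cu couple, Et2O) adds to 3 to give 4,4-dichloro-3-pentylcyclobut-2-en-1-one F1.
   - Zn dust, AcOH and TMEDA in EtOH remove both chlorines to give 3-pentylcyclobut-2-en-1-one F2.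
   - Heating F2 with methoxyacetylene 9 (the same benzannulation on an ester-free cyclobutenone) should give 3-methoxy-5-pentylphenol F3.
   - Magnesium-mediated ortho-formylation (MgCl2, Et3N, paraformaldehyde, MeCN, reflux), expected ortho to OH and para to OMe, leads to 2-hydroxy-4-methoxy-6-pentylbenzaldehyde F4.
   - Pinnick oxidation (NaClO2, NaH2PO4, 2-methylbut-2-ene, t-BuOH–H2O) delivers 15.

2. Step 4. The ester-bearing vinylketene may be diverted by oxa-6π closure onto the ester carbonyl (a 2-pyranone), by dimerisation, or the second ring opening may stall before the 6π closure. The fallback gives up the pericyclic ring construction for a classical one. It sets out from benzyl 2,4-dihydroxy-6-pentylbenzoate 17 of the ring B arm and returns at 14: selective Williamson methylation of the non-chelated 4-OH (MeI, 1 equiv, K2CO3, acetone, rt). No compound outside the list is formed (F0).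

3. Step 10. The mixed anhydride may acylate the unprotected 2-OH of a second molecule of 15, or the phenol of 20 may be trifluoroacetylated faster than it is aroylated. The fallback masks the 2-OH and changes the activation; it sets out from 14 and returns at target 23.
   - O-Benzylation (BnBr, K2CO3, DMF) gives benzyl 2-(benzyloxy)-4-methoxy-6-pentylbenzoate F5.
   - Saponification (KOH, DMSO–H2O, 80 °C) gives 2-(benzyloxy)-4-methoxy-6-pentylbenzoic acid F6.
   - Steglich esterification with 20 (DCC, DMAP, CH2Cl2) gives benzyl 4-{[2-(benzyloxy)-4-methoxy-6-pentylbenzoyl]oxy}-2-methoxy-6-pentylbenzoate F7.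
   - Hydrogenolysis (H2, 10% Pd/C, EtOAc) removes both benzyl groups to give 23.

**Further compounds**
F1 | step 2 | 4,4-dichloro-3-pentylcyclobut-2-en-1-one | CCCCCC1=CC(=O)C1(Cl)Cl
F2 | step 2 | 3-pentylcyclobut-2-en-1-one | CCCCCC1=CC(=O)C1
F3 | step 2 | 3-methoxy-5-pentylphenol | CCCCCc1cc(O)cc(OC)c1
F4 | step 2 | 2-hydroxy-4-methoxy-6-pentylbenzaldehyde | CCCCCc1cc(OC)cc(O)c1C=O
F0 | step 4 | none | none
F5 | step 10 | benzyl 2-(benzyloxy)-4-methoxy-6-pentylbenzoate | CCCCCc1cc(OC)cc(OCc2ccccc2)c1C(=O)OCc1ccccc1
F6 | step 10 | 2-(benzyloxy)-4-methoxy-6-pentylbenzoic acid | CCCCCc1cc(OC)cc(OCc2ccccc2)c1C(=O)O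
F7 | step 10 | benzyl 4-{[2-(benzyloxy)-4-methoxy-6-pentylbenzoyl]oxy}-2-methoxy-6-pentylbenzoate | CCCCCc1cc(OC)cc(OCc2ccccc2)c1C(=O)Oc1cc(CCCCC)c(C(=O)OCc2ccccc2)c(OC)c1
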